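**Plan** (oxane numbering: O1; C2 carries the methoxycatechol ring; C4 carries OH; C6 carries the C7–C8 chain to the catechol ring)
- Cuts: put back four O-benzyl groups and a C7=C8 double bond. Take C4–OH back to C4=O. Then cut C5–C6 (ring bond), O1–C6 (ether bond) and C2–C3 (propargylation).
- Enabling feature: C6 sits next to ring oxygen O1 and two carbons from the catechol ring. With C7=C8 unsaturated, a C6–H is α-oxy, allylic and vinylogously para-benzylic to the unhindered 4-oxygen of that ring. DDQ can therefore remove it as hydride, while C4, stored as an enol acetate, offers C5 as the nucleophile.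
- Forward order: aldehyde to homopropargylic alcohol (C2–C3), cinnamyl ether (O1–C6), alkyne to enol acetate, oxidative C–H cyclisation closing the only new ring (C5–C6), ketone reduction. One hydrogenation then removes the alkene and all benzyl groups.
- Stereochemistry: C2 comes from a catalyst-controlled propargylation. C6 is relayed from C2 through a chair transition state (2,6-cis). C4 follows from equatorial hydride attack on the 2,6-diequatorial ketone (axial OH, trans to both side chains).

Key step: step 7

Assumption: (S)-TRIP is taken to direct the allenylboronate to the Si face of the aromatic aldehyde, by analogy with the sense expected for aryl aldehydes. If the sense is opposite, (R)-TRIP is used and nothing else changes.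

Step 1
Reactants: 1 3,4-dihydroxy-5-methoxybenzaldehyde
Product: 2 3,4-bis(benzyloxy)-5-methoxybenzaldehyde
Conditions: BnBr, K2CO3, DMF, 60 °C, N2
Reagents that add atoms: benzyl bromide BrCc1ccccc1
Why: Williamson O-benzylation of both phenols with a carbonate base leaves the aldehyde and the methyl ether untouched and forms no stereocentre.

Step 2
Reactants: 2 3,4-bis(benzyloxy)-5-methoxybenzaldehyde
Product: 4 (1S)-1-[3,4-bis(benzyloxy)-5-methoxyphenyl]but-3-yn-1-ol, via pinacol borate ester 3 (not isolated)
Conditions: allenyl-Bpin, (S)-TRIP (cat.), 4 Å MS, toluene, −20 °C; aqueous work-up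
Reagents that add atoms: allenylboronic acid pinacol ester C=C=CB1OC(C)(C)C(C)(C)O1
Why: In this chiral phosphoric acid catalysed asymmetric propargylation (SE2′ allenylboration) the acid activates the boronate in a closed six-membered transition state, the 3,3′-aryl groups of the catalyst leave only the Si face of the aldehyde open, which sets C2 as S, and borate 3 is hydrolysed on work-up.

Step 3
Reactants: 5 3,4-bis(benzyloxy)benzaldehyde
Product: 6 (±)-1-[3,4-bis(benzyloxy)phenyl]prop-2-en-1-ol
Conditions: CH2=CHMgBr, THF, 0 °C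
Reagents that add atoms: vinylmagnesium bromide C=C[Mg]Br
Why: Grignard 1,2-addition to the aldehyde gives the racemic carbinol, whose stereocentre is erased in step 4.

Step 4
Reactants: 6 (±)-1-[3,4-bis(benzyloxy)phenyl]prop-2-en-1-ol
Product: 7 4-[(1E)-3-bromoprop-1-en-1-yl]-1,2-bis(benzyloxy)benzene
Conditions: PBr3 (0.4 equiv), Et2O, 0 °C; used crude
Reagents that add atoms: phosphorus tribromide BrP(Br)Br
Why: Bromination with allylic transposition (SN1′/SN2′) should work because the activated benzylic-allylic oxygen leaves easily and bromide ends at the terminal carbon, which gives the conjugated and thermodynamically preferred E-cinnamyl bromide.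

Step 5
Reactants: 4 (1S)-1-[3,4-bis(benzyloxy)-5-methoxyphenyl]but-3-yn-1-ol, 7 4-[(1E)-3-bromoprop-1-en-1-yl]-1,2-bis(benzyloxy)benzene
Product: 8 1,2-bis(benzyloxy)-5-[(1S)-1-{[(2E)-3-[3,4-bis(benzyloxy)phenyl]prop-2-en-1-yl]oxy}but-3-yn-1-yl]-3-methoxybenzene
Conditions: NaH (1.05 equiv), Bu4NI (cat.), THF–DMF, 0 °C to rt
Reagents that add atoms: none
Why: Williamson ether synthesis by SN2 attack at the primary allylic bromide does not touch the C2–O bond, so the S configuration is kept, and one equivalent of base leaves the alkyne C–H alone.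

Step 6
Reactants: 8 1,2-bis(benzyloxy)-5-[(1S)-1-{[(2E)-3-[3,4-bis(benzyloxy)phenyl]prop-2-en-1-yl]oxy}but-3-yn-1-yl]-3-methoxybenzene
Product: 9 (4S)-4-[3,4-bis(benzyloxy)-5-methoxyphenyl]-4-{[(2E)-3-[3,4-bis(benzyloxy)phenyl]prop-2-en-1-yl]oxy}but-1-en-2-yl acetate
Conditions: [RuCl2(p-cymene)]2 (cat.), P(2-furyl)3 (cat.), Na2CO3 (cat.), AcOH, toluene, 80 °C
Reagents that add atoms: acetic acid CC(=O)O
Why: Ruthenium-catalysed Markovnikov hydroacyloxylation of the terminal alkyne places acetate on the internal carbon (future C4) under buffered conditions that allylic and benzylic ethers tolerate, and it forms no stereocentre.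

Step 7
Reactants: 9 (4S)-4-[3,4-bis(benzyloxy)-5-methoxyphenyl]-4-{[(2E)-3-[3,4-bis(benzyloxy)phenyl]prop-2-en-1-yl]oxy}but-1-en-2-yl acetate
Product: 11 (2S,6R)-2-[3,4-bis(benzyloxy)-5-methoxyphenyl]-6-{(E)-2-[3,4-bis(benzyloxy)phenyl]ethenyl}oxan-4-one, via cinnamyl oxocarbenium ion 10 (not isolated)
Conditions: DDQ (1.2–1.5 equiv), 2,6-dichloropyridine, LiClO4 (cat.), 4 Å MS, ClCH2CH2Cl, −20 °C to rt
Reagents that add atoms: none
Why: DDQ removes one C6–H of 9 as hydride (electron transfer from the 3,4-bis(benzyloxy)styrene unit, then hydrogen loss) to give the (E,E)-oxocarbenium ion 10, whose charge is spread over O1, C6, C8 and the para-oxygen of the catechol ring; the terminal enol acetate carbon C5 then adds to C6 and the acetyl group is lost, which unmasks the C4 ketone and makes the C–C bond formation irreversible. The closest known reaction type is the DDQ-mediated oxidative C–H cleavage and cyclisation of allylic or benzylic ethers that carry an enol acetate, an oxidatively triggered Prins/Mukaiyama-type closure that gives 2,6-cis-tetrahydropyran-4-ones. The oxane ring closes in a 6-endo-trig mode at the O1=C6 bond (enol-endo with respect to the C4=C5 bond). The new stereocentre C6 is controlled by C2: in the chair transition state the C2 aryl group sits equatorial and the E geometry of O1=C6 places the styryl group equatorial too, so C5 attacks the face that gives the 2,6-cis (6R) product. The step needs site selectivity for C6–H over the benzylic C2–H and the eight ArOCH2Ph hydrogens, and this is secured by the lower oxidation potential of the dialkoxystyrene, by the two ortho neighbours that twist the para-oxygen of the 3,4,5-trioxygenated ring out of conjugation, by the poor alignment of the tertiary C2–H with its ring, and by the delocalisation of the benzyl ether oxygens into their arenes. Fast capture by the enol acetate also forestalls 2-oxonia-Cope exchange, so the S configuration at C2 is kept.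

Step 8
Reactants: 11 (2S,6R)-2-[3,4-bis(benzyloxy)-5-methoxyphenyl]-6-{(E)-2-[3,4-bis(benzyloxy)phenyl]ethenyl}oxan-4-one
Product: 12 (2S,4S,6R)-2-[3,4-bis(benzyloxy)-5-methoxyphenyl]-6-{(E)-2-[3,4-bis(benzyloxy)phenyl]ethenyl}oxan-4-ol
Conditions: L-Selectride, THF, −78 °C
Reagents that add atoms: none
Why: In this substrate-controlled reduction the bulky trialkylborohydride approaches the chair with both side chains equatorial along the equatorial trajectory, which sets C4 as the axial alcohol (4S, trans to the C2 and C6 groups), while the isolated styrene and the benzyl ethers are inert.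

Step 9
Reactants: 12 (2S,4S,6R)-2-[3,4-bis(benzyloxy)-5-methoxyphenyl]-6-{(E)-2-[3,4-bis(benzyloxy)phenyl]ethenyl}oxan-4-ol
Product: 13 (2S,4S,6S)-2-(3,4-dihydroxy-5-methoxyphenyl)-6-[2-(3,4-dihydroxyphenyl)ethyl]oxan-4-ol
Conditions: H2 (1 atm), 10% Pd/C, EtOAc–MeOH, rt
Reagents that add atoms: none
Why: Catalytic hydrogenation saturates C7=C8 and hydrogenolyses the four aryl benzyl ethers in one operation under neutral conditions, in which the cyclic C2–O1 benzylic ether should react far more slowly; no stereocentre is touched, and the C6 descriptor changes from R to S only through a change of CIP priorities.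

**Compound list**
1 | 3,4-dihydroxy-5-methoxybenzaldehyde | COc1cc(C=O)cc(O)c1O | starting material
2 | 3,4-bis(benzyloxy)-5-methoxybenzaldehyde | COc1cc(C=O)cc(OCc2ccccc2)c1OCc1ccccc1 | intermediate
3 | pinacol borate ester of 4, 2-{[(1S)-1-[3,4-bis(benzyloxy)-5-methoxyphenyl]but-3-yn-1-yl]oxy}-4,4,5,5-tetramethyl-1,3,2-dioxaborolane | COc1cc([C@@H](OB2OC(C)(C)C(C)(C)O2)CC#C)cc(OCc2ccccc2)c1OCc1ccccc1 | intermediate
4 | (1S)-1-[3,4-bis(benzyloxy)-5-methoxyphenyl]but-3-yn-1-ol | COc1cc([C@@H](O)CC#C)cc(OCc2ccccc2)c1OCc1ccccc1 | intermediate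
5 | 3,4-bis(benzyloxy)benzaldehyde | O=Cc1ccc(OCc2ccccc2)c(OCc2ccccc2)c1 | starting material
6 | (±)-1-[3,4-bis(benzyloxy)phenyl]prop-2-en-1-ol | C=CC(O)c1ccc(OCc2ccccc2)c(OCc2ccccc2)c1 | intermediate
7 | 4-[(1E)-3-bromoprop-1-en-1-yl]-1,2-bis(benzyloxy)benzene | BrC/C=C/c1ccc(OCc2ccccc2)c(OCc2ccccc2)c1 | intermediate
8 | 1,2-bis(benzyloxy)-5-[(1S)-1-{[(2E)-3-[3,4-bis(benzyloxy)phenyl]prop-2-en-1-yl]oxy}but-3-yn-1-yl]-3-methoxybenzene | COc1cc([C@@H](OC/C=C/c2ccc(OCc3ccccc3)c(OCc3ccccc3)c2)CC#C)cc(OCc2ccccc2)c1OCc1ccccc1 | intermediate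
9 | (4S)-4-[3,4-bis(benzyloxy)-5-methoxyphenyl]-4-{[(2E)-3-[3,4-bis(benzyloxy)phenyl]prop-2-en-1-yl]oxy}but-1-en-2-yl acetate | COc1cc([C@@H](OC/C=C/c2ccc(OCc3ccccc3)c(OCc3ccccc3)c2)CC(=C)OC(C)=O)cc(OCc2ccccc2)c1OCc1ccccc1 | intermediate
10 | (E,E)-cinnamyl oxocarbenium ion, [(1S)-3-acetoxy-1-[3,4-bis(benzyloxy)-5-methoxyphenyl]but-3-en-1-yl][(2E)-3-[3,4-bis(benzyloxy)phenyl]prop-2-en-1-ylidene]oxonium | COc1cc([C@@H](/[O+]=C/C=C/c2ccc(OCc3ccccc3)c(OCc3ccccc3)c2)CC(=C)OC(C)=O)cc(OCc2ccccc2)c1OCc1ccccc1 | intermediate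
11 | (2S,6R)-2-[3,4-bis(benzyloxy)-5-methoxyphenyl]-6-{(E)-2-[3,4-bis(benzyloxy)phenyl]ethenyl}oxan-4-one | COc1cc([C@@H]2CC(=O)C[C@H](/C=C/c3ccc(OCc4ccccc4)c(OCc4ccccc4)c3)O2)cc(OCc2ccccc2)c1OCc1ccccc1 | intermediate
12 | (2S,4S,6R)-2-[3,4-bis(benzyloxy)-5-methoxyphenyl]-6-{(E)-2-[3,4-bis(benzyloxy)phenyl]ethenyl}oxan-4-ol | COc1cc([C@@H]2C[C@@H](O)C[C@H](/C=C/c3ccc(OCc4ccccc4)c(OCc4ccccc4)c3)O2)cc(OCc2ccccc2)c1OCc1ccccc1 | intermediate
13 | (2S,4S,6S)-2-(3,4-dihydroxy-5-methoxyphenyl)-6-[2-(3,4-dihydroxyphenyl)ethyl]oxan-4-ol | COc1cc([C@@H]2C[C@@H](O)C[C@H](CCc3ccc(O)c(O)c3)O2)cc(O)c1O | target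

Total step count: 9. Longest linear sequence: 7 steps (steps 1, 2, 5, 6, 7, 8, 9; the branch through steps 3 and 4 is equally long).

**Steps most likely to fail**

**Step 7.**
- What may go wrong: hydride abstraction at the wrong site (C2–H or a benzyl ether CH2), slow capture of the strongly stabilised cation, or further oxidation of the product.
- The fallback sets out from 4 and 5 and comes back at 11. It builds the same kind of cation by condensation, without an oxidant.
- Gold(I)-catalysed Markovnikov hydration of the alkyne of 4 would give (4S)-4-[3,4-bis(benzyloxy)-5-methoxyphenyl]-4-hydroxybutan-2-one F1.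
- Double silylation under kinetic control (LiHMDS, TMSCl in situ quench, THF, −78 °C) would give (S)-[1-[3,4-bis(benzyloxy)-5-methoxyphenyl]-3-(trimethylsilyloxy)but-3-en-1-yl]oxytrimethylsilane F2.
- Wittig homologation of 5 with (triphenylphosphoranylidene)acetaldehyde would give (E)-3-[3,4-bis(benzyloxy)phenyl]prop-2-enal F3.
- TMSOTf-catalysed condensation of F2 with F3 (CH2Cl2, −78 °C, silyl enol ether Prins cyclisation) should close the same C5–C6 bond through the same chair and deliver 11.

**Step 9.**
- What may go wrong: reductive cleavage of the allylic C6–O1 bond before the alkene is saturated, or of the benzylic C2–O1 bond, with ring opening.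
- The fallback sets out from 12 and comes back at 13. It avoids palladium and hydrogen altogether.
- Diimide (2-nitrobenzenesulfonyl hydrazide, Et3N, CH2Cl2) would saturate C7=C8 without any C–O cleavage. This gives (2S,4S,6S)-2-[3,4-bis(benzyloxy)-5-methoxyphenyl]-6-{2-[3,4-bis(benzyloxy)phenyl]ethyl}oxan-4-ol F4.
- Lewis acid debenzylation of F4 with BCl3 and pentamethylbenzene as cation scavenger (CH2Cl2, −78 °C) would then release 13.

**Step 2.**
- What may go wrong: poor facial discrimination or slow turnover with the hindered, electron-rich aldehyde.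
- The fallback sets out from 2 and comes back at 4. It replaces asymmetric catalysis by resolution.
- Zinc-mediated Barbier propargylation of 2 with propargyl bromide would give racemic 1-[3,4-bis(benzyloxy)-5-methoxyphenyl]but-3-yn-1-ol F5.
- Lipase-catalysed acylation (immobilised Candida antarctica lipase B, vinyl acetate, MTBE) should follow the empirical preference for secondary carbinols with one large aryl and one medium CH2 substituent. It should convert the R enantiomer into (1R)-1-[3,4-bis(benzyloxy)-5-methoxyphenyl]but-3-yn-1-yl acetate F6.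
- The unreacted S alcohol 4 is then separated by chromatography.

Further compounds
F1 | step 7 | (4S)-4-[3,4-bis(benzyloxy)-5-methoxyphenyl]-4-hydroxybutan-2-one | COc1cc([C@@H](O)CC(C)=O)cc(OCc2ccccc2)c1OCc1ccccc1
F2 | step 7 | (S)-[1-[3,4-bis(benzyloxy)-5-methoxyphenyl]-3-(trimethylsilyloxy)but-3-en-1-yl]oxytrimethylsilane | COc1cc([C@@H](O[Si](C)(C)C)CC(=C)O[Si](C)(C)C)cc(OCc2ccccc2)c1OCc1ccccc1
F3 | step 7 | (E)-3-[3,4-bis(benzyloxy)phenyl]prop-2-enal | O=C/C=C/c1ccc(OCc2ccccc2)c(OCc2ccccc2)c1
F4 | step 9 | (2S,4S,6S)-2-[3,4-bis(benzyloxy)-5-methoxyphenyl]-6-{2-[3,4-bis(benzyloxy)phenyl]ethyl}oxan-4-ol | COc1cc([C@@H]2C[C@@H](O)C[C@H](CCc3ccc(OCc4ccccc4)c(OCc4ccccc4)c3)O2)cc(OCc2ccccc2)c1OCc1ccccc1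
F5 | step 2 | racemic 1-[3,4-bis(benzyloxy)-5-methoxyphenyl]but-3-yn-1-ol | COc1cc(C(O)CC#C)cc(OCc2ccccc2)c1OCc1ccccc1
F6 | step 2 | (1R)-1-[3,4-bis(benzyloxy)-5-methoxyphenyl]but-3-yn-1-yl acetate | COc1cc([C@H](OC(C)=O)CC#C)cc(OCc2ccccc2)c1OCc1ccccc1
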